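The coumarin is cut at C4–C4a and O1–C2. This releases the benzo ring (ring A) as symmetric phloroglucinol, plus a C2–C3–C4 unit that already bears the aryl group (ring B). The cut exploits C4a, which lies ortho to C5 and C8a and para to C7, so all three oxygens of ring A push electron density onto it. In one operation a ring carbon of phloroglucinol attacks an acid-activated enamino ester and the flanking phenol lactonises, completing the pyranone (ring C). The precursor is a methyl 2-aryl-3-(dimethylamino)acrylate with MOM-protected, prenylated ring B, made from resorcinol in five steps. The two remaining phenols are differentiated afterwards.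

Key step: step 6

Remark: the target has no stereocentre and its prenyl alkene ends in two methyl groups, so no configuration has to be set; the E geometry drawn for the enamino ester is the expected one and is erased in the key step.

Step 1
Reactants: 1 resorcinol
Product: 2 resorcinol bis(MOM) ether (1,3-bis(methoxymethoxy)benzene)
Conditions: NaH (2.4 equiv), MOMCl (2.4 equiv), DMF, 0 °C → rt
Reagents that add atoms: chloromethyl methyl ether (MOMCl), COCCl
Why: Double Williamson-type O-alkylation of the bis-phenoxide by the hard electrophile MOMCl should give the bis-acetal, which protects both phenols against base and serves as the directing group for the two metalations that follow.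

Step 2
Reactants: 2 resorcinol bis(MOM) ether; 3 prenyl bromide
Product: 5 prenylated bis(MOM) ether (1,3-bis(methoxymethoxy)-2-(3-methylbut-2-en-1-yl)benzene), via aryllithium 4 (not isolated)
Conditions: n-BuLi (1.1 equiv), THF, 0 °C → rt; CuI (10 mol %), 3 (1.2 equiv), −30 °C → rt
Reagents that add atoms: none
Why: Directed ortho-metalation occurs at C2, the ring CH flanked and coordinated by both OMOM groups, and copper-catalysed allylic substitution of the primary bromide at its unhindered carbon should deliver the linear prenyl group.

Step 3
Reactants: 5 prenylated bis(MOM) ether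
Product: 7 aryl iodide (1-iodo-2,4-bis(methoxymethoxy)-3-(3-methylbut-2-en-1-yl)benzene), via aryllithium 6 (not isolated)
Conditions: n-BuLi (1.2 equiv), TMEDA (1.2 equiv), Et2O, 0 °C; I2 (1.3 equiv), THF, −78 °C → rt
Reagents that add atoms: iodine, II
Why: A second directed ortho-metalation, steered by coordination of the base to an OMOM oxygen, should remove the ortho ring proton (C4 and C6 are equivalent by symmetry) faster than the CH2 of the prenyl group, whose anion would be twisted out of conjugation by its two ortho substituents, and iodine traps the aryllithium (iodolysis).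

Step 4
Reactants: 7 aryl iodide; 8 methyl bromoacetate
Product: 10 methyl arylacetate (methyl 2-[2,4-bis(methoxymethoxy)-3-(3-methylbut-2-en-1-yl)phenyl]acetate), via Reformatsky reagent 9 (not isolated)
Conditions: 8 (1.8 equiv), Zn dust, TMSCl (3 mol %), THF, 40 °C; then 7, Pd2(dba)3 (2 mol %), XPhos (8 mol %), THF, 60 °C
Reagents that add atoms: none
Why: Negishi-type cross-coupling of a Reformatsky reagent (palladium-catalysed alpha-arylation of an acetate): oxidative addition of the aryl iodide to zerovalent palladium, transmetalation from zinc and reductive elimination install the CH2CO2Me arm in one step, and the mild zinc enolate leaves acetals and alkene untouched.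

Step 5
Reactants: 10 methyl arylacetate
Product: 11 enamino ester (methyl (E)-2-[2,4-bis(methoxymethoxy)-3-(3-methylbut-2-en-1-yl)phenyl]-3-(dimethylamino)acrylate)
Conditions: t-BuOCH(NMe2)2 (2.5 equiv), toluene, 100 °C
Reagents that add atoms: tert-butoxybis(dimethylamino)methane (Bredereck's reagent), CC(C)(C)OC(N(C)C)N(C)C
Why: Aminomethylenation of an active methylene group: the aminal ester ionises to a formamidinium ion and tert-butoxide, which deprotonates the arylacetate, and loss of dimethylamine from the adduct gives the push–pull alkene; this reagent is preferred to DMF dimethyl acetal since the electron-rich aryl group lowers the CH acidity.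

Step 6
Reactants: 11 enamino ester; 12 phloroglucinol
Product: 14 dihydroxycoumarin (3-[2,4-bis(methoxymethoxy)-3-(3-methylbut-2-en-1-yl)phenyl]-5,7-dihydroxy-2H-chromen-2-one), via Z-acrylate 13 (not isolated)
Conditions: 12 (anhydrous, 2.5 equiv), glacial AcOH, 70 °C, N2
Reagents that add atoms: none
Why: Acetic acid protonates 11 at its alpha carbon to give an iminium ion, a ring carbon of 12 attacks the iminium carbon (Friedel–Crafts/Mannich type) to make C4–C4a, and the electron-rich ring then expels dimethylamine to give acrylate 13, whose E and Z forms interconvert in the acidic medium. In the Z form the phenol next to the new bond adds to the ester carbonyl and methanol leaves, a 6-exo-trig acyl substitution that makes O1–C2 and closes ring C irreversibly as the aromatic coumarin. The closest known reaction type is the Pechmann-type condensation of polyhydric phenols and naphthols with 2-substituted 3-(dimethylamino)propenoates or alpha-formyl arylacetates in hot acetic acid. No stereocentre is formed and the alkene geometry of 11 is lost. Site selectivity is not required because the three CH positions and the three OH groups of 12 are related by symmetry, while single annulation rests on the excess of 12 and on the electron-withdrawing lactone of 14. The weak acid, buffered by the liberated dimethylamine, and the moderate temperature are chosen so that the aryl MOM ethers and the prenyl alkene should persist.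

Step 7
Reactants: 14 dihydroxycoumarin
Product: 15 7-O-MOM coumarin (3-[2,4-bis(methoxymethoxy)-3-(3-methylbut-2-en-1-yl)phenyl]-5-hydroxy-7-(methoxymethoxy)-2H-chromen-2-one)
Conditions: K2CO3 (1.05 equiv), MOMCl (1.0 equiv, slow addition), acetone, 0 °C
Reagents that add atoms: chloromethyl methyl ether (MOMCl), COCCl
Why: Williamson-type O-alkylation with base and electrophile both limiting: the 7-OH, para to C4a and conjugated with the lactone carbonyl along the long axis of the coumarin, is the more acidic and less hindered phenol (the 5-OH sits peri to H4), so its phenoxide should be formed and alkylated first.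

Step 8
Reactants: 15 7-O-MOM coumarin
Product: 16 5-O-methyl coumarin (3-[2,4-bis(methoxymethoxy)-3-(3-methylbut-2-en-1-yl)phenyl]-5-methoxy-7-(methoxymethoxy)-2H-chromen-2-one)
Conditions: MeI (3 equiv), K2CO3 (2 equiv), acetone, 40 °C
Reagents that add atoms: iodomethane (MeI), CI
Why: Williamson ether synthesis on the only free phenol left, under conditions to which the lactone, the three acetals and the alkene are inert.

Step 9
Reactants: 16 5-O-methyl coumarin
Product: 17 target (3-[2,4-dihydroxy-3-(3-methylbut-2-en-1-yl)phenyl]-7-hydroxy-5-methoxy-2H-chromen-2-one)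
Conditions: conc. HCl (cat.), MeOH–THF, 25–35 °C
Reagents that add atoms: none
Why: Acid-catalysed acetal methanolysis should remove the three aryl MOM groups as dimethoxymethane under the dilute, near-ambient conditions commonly applied to ortho-prenylated phenols, at which protonation of the trisubstituted alkene should remain slow and the lactone and aryl methyl ether are untouched.

Compound list
1 | resorcinol (benzene-1,3-diol) | Oc1cccc(O)c1 | starting material
2 | 1,3-bis(methoxymethoxy)benzene | COCOc1cccc(OCOC)c1 | intermediate
3 | prenyl bromide (1-bromo-3-methylbut-2-ene) | CC(C)=CCBr | starting material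
4 | [2,6-bis(methoxymethoxy)phenyl]lithium | [Li]c1c(OCOC)cccc1OCOC | intermediate
5 | 1,3-bis(methoxymethoxy)-2-(3-methylbut-2-en-1-yl)benzene | COCOc1cccc(OCOC)c1CC=C(C)C | intermediate
6 | [2,4-bis(methoxymethoxy)-3-(3-methylbut-2-en-1-yl)phenyl]lithium | [Li]c1ccc(OCOC)c(CC=C(C)C)c1OCOC | intermediate
7 | 1-iodo-2,4-bis(methoxymethoxy)-3-(3-methylbut-2-en-1-yl)benzene | Ic1ccc(OCOC)c(CC=C(C)C)c1OCOC | intermediate
8 | methyl bromoacetate | COC(=O)CBr | starting material
9 | bromo(2-methoxy-2-oxoethyl)zinc | COC(=O)C[Zn]Br | intermediate
10 | methyl 2-[2,4-bis(methoxymethoxy)-3-(3-methylbut-2-en-1-yl)phenyl]acetate | COC(=O)Cc1ccc(OCOC)c(CC=C(C)C)c1OCOC | intermediate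
11 | methyl (E)-2-[2,4-bis(methoxymethoxy)-3-(3-methylbut-2-en-1-yl)phenyl]-3-(dimethylamino)acrylate | COC(=O)/C(=C/N(C)C)c1ccc(OCOC)c(CC=C(C)C)c1OCOC | intermediate
12 | phloroglucinol (benzene-1,3,5-triol) | Oc1cc(O)cc(O)c1 | starting material
13 | methyl (Z)-2-[2,4-bis(methoxymethoxy)-3-(3-methylbut-2-en-1-yl)phenyl]-3-(2,4,6-trihydroxyphenyl)acrylate | COC(=O)/C(=C\c1c(O)cc(O)cc1O)c1ccc(OCOC)c(CC=C(C)C)c1OCOC | intermediate
14 | 3-[2,4-bis(methoxymethoxy)-3-(3-methylbut-2-en-1-yl)phenyl]-5,7-dihydroxy-2H-chromen-2-one | Oc1cc(O)c2cc(-c3ccc(OCOC)c(CC=C(C)C)c3OCOC)c(=O)oc2c1 | intermediate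
15 | 3-[2,4-bis(methoxymethoxy)-3-(3-methylbut-2-en-1-yl)phenyl]-5-hydroxy-7-(methoxymethoxy)-2H-chromen-2-one | COCOc1cc(O)c2cc(-c3ccc(OCOC)c(CC=C(C)C)c3OCOC)c(=O)oc2c1 | intermediate
16 | 3-[2,4-bis(methoxymethoxy)-3-(3-methylbut-2-en-1-yl)phenyl]-5-methoxy-7-(methoxymethoxy)-2H-chromen-2-one | COCOc1cc(OC)c2cc(-c3ccc(OCOC)c(CC=C(C)C)c3OCOC)c(=O)oc2c1 | intermediate
17 | 3-[2,4-dihydroxy-3-(3-methylbut-2-en-1-yl)phenyl]-7-hydroxy-5-methoxy-2H-chromen-2-one | COc1cc(O)cc2oc(=O)c(-c3ccc(O)c(CC=C(C)C)c3O)cc12 | target

Total step count: 9. Longest linear sequence: 9 steps (1 → 17); 3, 8 and 12 enter as purchased materials.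

Steps most likely to fail

Step 6.
- What may go wrong:
  - C-alkylation may be too slow at a temperature the acetals tolerate.
  - The 2'-acetal oxygen may attack the iminium carbon, with loss of its MOM group.
  - The transient quinone methide may be captured by a second molecule of 12.
  - A second annulation may occur on the product.
- Fallback (Perkin-type closure at C3–C4 in a basic medium): it sets out from 10. Saponification (LiOH, THF–H2O, rt) would give 2-[2,4-bis(methoxymethoxy)-3-prenylphenyl]acetic acid F1. F1 is condensed with commercial 2,4,6-trihydroxybenzaldehyde (O=Cc1c(O)cc(O)cc1O) in Ac2O–Et3N at about 100 °C, conditions harmless to MOM ethers and to the alkene. This would give the 5,7-diacetoxy-3-arylcoumarin F2. Methanolysis of the two phenolic acetates (K2CO3, MeOH, 0 °C) comes back to the route at 14.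

Step 7.
- What may go wrong: discrimination between the two phenols may be insufficient, because both are conjugated with the lactone and no hydrogen bond masks the 5-OH. Alkylation at the wrong oxygen and double alkylation would then compete.
- Fallback (the methyl ether arrives with ring A, so no phenol has to be singled out): it sets out from 11. The annulation of step 6 is run with commercial 5-methoxyresorcinol (COc1cc(O)cc(O)c1) in place of 12.
  - Attack through C4 or C6 of this nucleophile would give 3-[2,4-bis(methoxymethoxy)-3-prenylphenyl]-7-hydroxy-5-methoxycoumarin F3.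
  - Attack through C2 would give the 5-hydroxy-7-methoxy isomer F4, which has to be removed by chromatography.
  - Two of the three ring positions lead to F3.
  - Acidic methanolysis of F3 as in step 9 comes back to the route at 17 and bypasses 14, 15 and 16.

Step 9.
- What may go wrong: a flanking phenol or methanol may add to the protonated prenyl alkene before the last acetal has been cleaved.
- Fallback (acetal-to-silyl-ether exchange without free Brønsted acid, then neutral desilylation): it sets out from 16. Treatment with TMSOTf and 2,2'-bipyridyl in MeCN at 0 °C → rt would convert the three aryl MOM ethers into the tris(trimethylsilyl) ether F5, the bipyridyl taking up the methoxymethyl cation and buffering the medium. Stirring F5 with water (or KF in MeOH) at rt hydrolyses the aryl silyl ethers and comes back to the route at 17.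

Further compounds
F1 | step 6 | 2-[2,4-bis(methoxymethoxy)-3-(3-methylbut-2-en-1-yl)phenyl]acetic acid | OC(=O)Cc1ccc(OCOC)c(CC=C(C)C)c1OCOC
F2 | step 6 | 3-[2,4-bis(methoxymethoxy)-3-(3-methylbut-2-en-1-yl)phenyl]-2-oxo-2H-chromene-5,7-diyl diacetate | CC(=O)Oc1cc(OC(C)=O)c2cc(-c3ccc(OCOC)c(CC=C(C)C)c3OCOC)c(=O)oc2c1
F3 | step 7 | 3-[2,4-bis(methoxymethoxy)-3-(3-methylbut-2-en-1-yl)phenyl]-7-hydroxy-5-methoxy-2H-chromen-2-one | COc1cc(O)cc2oc(=O)c(-c3ccc(OCOC)c(CC=C(C)C)c3OCOC)cc12
F4 | step 7 | 3-[2,4-bis(methoxymethoxy)-3-(3-methylbut-2-en-1-yl)phenyl]-5-hydroxy-7-methoxy-2H-chromen-2-one | COc1cc(O)c2cc(-c3ccc(OCOC)c(CC=C(C)C)c3OCOC)c(=O)oc2c1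
F5 | step 9 | 5-methoxy-3-[3-(3-methylbut-2-en-1-yl)-2,4-bis(trimethylsilyloxy)phenyl]-7-(trimethylsilyloxy)-2H-chromen-2-one | COc1cc(O[Si](C)(C)C)cc2oc(=O)c(-c3ccc(O[Si](C)(C)C)c(CC=C(C)C)c3O[Si](C)(C)C)cc12
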